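**Plan**

- Retrosynthesis: the acetate, the four benzyl groups and the open carboxyl are traced back to a 3,4-dihydroisocoumarin. That lactone is cut at three bonds (aryl C6–C1' of the side chain, aryl C1–C(=O) and C(=O)–O) into an aryl iodide, a terminal epoxide and carbon monoxide.
- Enabling feature: ring carbons C2 (oxygen), C1 (carboxyl) and C6 (side chain) are neighbours. The carboxyl carbon reaches the oxygen on C2' through aryl C1, aryl C6 and C1', which is the seco form of a six-membered lactone ring. The C2 oxygen leaves only one free C–H next to an iodine placed on C1.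
- Forward: the resorcinol dibenzyl ether is iodinated. The C13 chain is made by Grignard opening of epichlorohydrin and closed to the epoxide. One palladium/norbornene (Catellani-type) step joins chain and arene and closes the lactone, the only ring formed. The lactone is then opened, the acid benzylated, the alcohol acetylated and all benzyl groups removed.
- Stereochemistry: the single (R) centre at C2' comes from (R)-epichlorohydrin; its C–O bond is never broken.

Key step: step 5

Remark: carbon monoxide is counted as a reactant of the key step, and every hydroxyl and the carboxyl are carried as benzyl derivatives so that one neutral hydrogenolysis ends the route.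

**Step 1**
Reactants: 1 1,3-bis(benzyloxy)benzene
Product: 2 2,4-bis(benzyloxy)-1-iodobenzene
Conditions: NIS (1.0 equiv), MeCN, 0 °C to rt, dark
Reagents that add atoms: N-iodosuccinimide, O=C1CCC(=O)N1I
Why: Electrophilic aromatic iodination should go to C4, which is para to one ether and ortho to the other and less crowded than C2 between the two ethers.

**Step 2**
Reactants: 3 10-bromodecan-1-ol
Product: 4 {[(10-bromodecyl)oxy]methyl}benzene
Conditions: benzyl 2,2,2-trichloroacetimidate (1.3 equiv), TfOH (5 mol%), CH2Cl2/cyclohexane, 0 °C to rt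
Reagents that add atoms: benzyl 2,2,2-trichloroacetimidate, N=C(OCc1ccccc1)C(Cl)(Cl)Cl
Why: Acid-catalysed O-benzylation with a trichloroacetimidate protects the alcohol without forming an alkoxide, so the primary bromide is not displaced.

**Step 3**
Reactants: 4 {[(10-bromodecyl)oxy]methyl}benzene, 5 (R)-epichlorohydrin
Product: 7 (2R)-13-(benzyloxy)-1-chlorotridecan-2-ol, via alkylmagnesium bromide 6 (not isolated)
Conditions: Mg turnings, cat. I2, THF, 40 °C; then CuI (10 mol%), 5, THF, −40 to −20 °C; aqueous work-up
Reagents that add atoms: magnesium, [Mg] (taken up in intermediate 6 only)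
Why: Copper-catalysed Grignard opening of a terminal epoxide (SN2 at the ring CH2) should be faster than displacement of chloride, and since the carbinol carbon is not attacked the (R) centre is retained.

**Step 4**
Reactants: 7 (2R)-13-(benzyloxy)-1-chlorotridecan-2-ol
Product: 8 (2R)-2-[11-(benzyloxy)undecyl]oxirane
Conditions: powdered NaOH (3 equiv), Et2O, 0 °C to rt
Reagents that add atoms: none
Why: Intramolecular Williamson etherification (3-exo-tet) displaces the primary chloride, and because the C–O bond at the carbinol carbon stays intact the (R) configuration is kept.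

**Step 5**
Reactants: 2 2,4-bis(benzyloxy)-1-iodobenzene, 8 (2R)-2-[11-(benzyloxy)undecyl]oxirane, 9 carbon monoxide
Product: 10 (3R)-6,8-bis(benzyloxy)-3-[11-(benzyloxy)undecyl]-3,4-dihydro-1H-isochromen-1-one
Conditions: Pd(OAc)2 (10 mol%), XPhos (20 mol%), norbornene (1.5 equiv), K2CO3 (2 equiv), 8 (1.5 equiv), NMP, 70 °C, argon; 9 fed as gas by syringe pump (about 1.5 equiv over 10 h)
Reagents that add atoms: none
Why: Proposed new method: zerovalent palladium should insert into the C–I bond of 2, and norbornene carbopalladation followed by base-assisted palladation of the only free ortho C–H (C6) gives an aryl–norbornyl palladacycle of divalent palladium; this opens 8 at its CH2 terminus by SN2-type oxidative addition to tetravalent palladium, reductive elimination forms the aryl C6–CH2 bond, norbornene is extruded by β-carbon elimination once both ortho positions are filled, and the arylpalladium at C1 inserts CO to an aroylpalladium species that acylates the pendant alkoxide. The closest known reactions are Catellani ortho-alkylations of aryl iodides with epoxides that end in a Heck or C–O termination at the ipso carbon, and the palladium-catalysed carbonylative lactonisation of 2-(2-haloaryl)ethanols; joining the two in one catalytic cycle is the untested part. The six-membered lactone, the only ring formed, closes by 6-exo-trig attack of the alkoxide oxygen on the acylpalladium carbon (equivalently, C–O reductive elimination from a seven-membered acyl alkoxide palladacycle). No stereocentre is created: C3 is the epoxide carbon whose C–O bond is never broken, so the (R) configuration is carried over unchanged. Site selectivity rests on the benzyloxy group at C2, which leaves C6–H as the single ortho position and forces norbornene extrusion after one alkylation, and regioselective epoxide opening rests on the unhindered CH2 terminus. The order of events (CO must not intercept the arylpalladium iodide or the palladacycle, yet must beat C–O reductive elimination to the 2,3-dihydrobenzofuran) is to be secured by keeping the CO concentration low through the syringe-pump feed.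

**Step 6**
Reactants: 10 (3R)-6,8-bis(benzyloxy)-3-[11-(benzyloxy)undecyl]-3,4-dihydro-1H-isochromen-1-one
Product: 12 benzyl 2,4-bis(benzyloxy)-6-[(2R)-13-(benzyloxy)-2-hydroxytridecyl]benzoate, via potassium carboxylate 11 (not isolated)
Conditions: KOH (1.1 equiv), THF/H2O, 50 °C; evaporate to dryness; BnBr (1.3 equiv), DMF, 0 °C to rt
Reagents that add atoms: potassium hydroxide, [K+].[OH-]; benzyl bromide, BrCc1ccccc1
Why: Saponification followed by SN2 O-alkylation of the carboxylate, with no acidification in between, should keep the hydroxy acid from closing back to the lactone, and the secondary hydroxyl stays free because no alkoxide is generated.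

**Step 7**
Reactants: 12 benzyl 2,4-bis(benzyloxy)-6-[(2R)-13-(benzyloxy)-2-hydroxytridecyl]benzoate
Product: 13 benzyl 2-[(2R)-2-(acetyloxy)-13-(benzyloxy)tridecyl]-4,6-bis(benzyloxy)benzoate
Conditions: Ac2O (3 equiv), pyridine, DMAP (10 mol%), CH2Cl2, 0 °C, on freshly prepared 12
Reagents that add atoms: acetic anhydride, CC(=O)OC(C)=O
Why: DMAP-catalysed O-acetylation of the secondary alcohol should outpace attack of that hydroxyl on the hindered 2,6-disubstituted benzoate, and the stereocentre is not involved.

**Step 8**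
Reactants: 13 benzyl 2-[(2R)-2-(acetyloxy)-13-(benzyloxy)tridecyl]-4,6-bis(benzyloxy)benzoate
Product: 14 2-[(2R)-2-(acetyloxy)-13-hydroxytridecyl]-4,6-dihydroxybenzoic acid
Conditions: H2 (1 atm), 10% Pd/C, EtOAc, rt
Reagents that add atoms: none
Why: Catalytic hydrogenolysis cleaves the two aryl benzyl ethers, the alkyl benzyl ether and the benzyl ester under neutral conditions, while the secondary acetate (homobenzylic, not benzylic) and the stereocentre should stay untouched.

**Compound list**

1 | 1,3-bis(benzyloxy)benzene | c1ccc(COc2cccc(OCc3ccccc3)c2)cc1 | starting material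
2 | 2,4-bis(benzyloxy)-1-iodobenzene | Ic1ccc(OCc2ccccc2)cc1OCc1ccccc1 | intermediate
3 | 10-bromodecan-1-ol | OCCCCCCCCCCBr | starting material
4 | {[(10-bromodecyl)oxy]methyl}benzene | BrCCCCCCCCCCOCc1ccccc1 | intermediate
5 | (R)-epichlorohydrin | ClC[C@H]1CO1 | starting material
6 | [10-(benzyloxy)decyl]magnesium bromide | Br[Mg]CCCCCCCCCCOCc1ccccc1 | intermediate (not isolated)
7 | (2R)-13-(benzyloxy)-1-chlorotridecan-2-ol | ClC[C@H](O)CCCCCCCCCCCOCc1ccccc1 | intermediate
8 | (2R)-2-[11-(benzyloxy)undecyl]oxirane | O1[C@H](CCCCCCCCCCCOCc2ccccc2)C1 | intermediate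
9 | carbon monoxide | [C-]#[O+] | starting material
10 | (3R)-6,8-bis(benzyloxy)-3-[11-(benzyloxy)undecyl]-3,4-dihydro-1H-isochromen-1-one | O=C1O[C@H](CCCCCCCCCCCOCc2ccccc2)Cc2cc(OCc3ccccc3)cc(OCc3ccccc3)c12 | intermediate
11 | potassium 2,4-bis(benzyloxy)-6-[(2R)-13-(benzyloxy)-2-hydroxytridecyl]benzoate | [K+].[O-]C(=O)c1c(OCc2ccccc2)cc(OCc2ccccc2)cc1C[C@H](O)CCCCCCCCCCCOCc1ccccc1 | intermediate (not isolated)
12 | benzyl 2,4-bis(benzyloxy)-6-[(2R)-13-(benzyloxy)-2-hydroxytridecyl]benzoate | O=C(OCc1ccccc1)c1c(OCc2ccccc2)cc(OCc2ccccc2)cc1C[C@H](O)CCCCCCCCCCCOCc1ccccc1 | intermediate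
13 | benzyl 2-[(2R)-2-(acetyloxy)-13-(benzyloxy)tridecyl]-4,6-bis(benzyloxy)benzoate | CC(=O)O[C@H](CCCCCCCCCCCOCc1ccccc1)Cc1cc(OCc2ccccc2)cc(OCc2ccccc2)c1C(=O)OCc1ccccc1 | intermediate
14 | 2-[(2R)-2-(acetyloxy)-13-hydroxytridecyl]-4,6-dihydroxybenzoic acid | CC(=O)O[C@H](CCCCCCCCCCCO)Cc1cc(O)cc(O)c1C(=O)O | target

**Step count and risks**

Total: 8 steps. Longest linear sequence: 7 steps (steps 2 to 8, from 10-bromodecan-1-ol).

Steps most likely to fail:

1. Step 5. CO may bind palladium before the ortho-alkylation is complete, inserting into the arylpalladium iodide or the palladacycle or poisoning the catalyst. With too little CO, C–O reductive elimination without carbonylation may take over. The fallback uses known chemistry, sets out from epoxide 8 and returns at lactone 10. Commercial 1,3-bis(benzyloxy)-5-bromobenzene F1 is converted with Mg in THF into [3,5-bis(benzyloxy)phenyl]magnesium bromide F2. Under CuI catalysis this opens 8 at its CH2 to give (2R)-1-[3,5-bis(benzyloxy)phenyl]-13-(benzyloxy)tridecan-2-ol F3. NIS in MeCN should iodinate the ring position ortho to the side chain and para to an ether, giving (2R)-1-[3,5-bis(benzyloxy)-2-iodophenyl]-13-(benzyloxy)tridecan-2-ol F4. Intramolecular alkoxycarbonylation with PdCl2(PPh3)2, CO (1 atm) and K2CO3 in DMF at 90 °C then closes 10.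

2. Step 6. The hydroxy ester may close back to the lactone with loss of benzyl alcohol during alkylation, work-up or the following acylation, and hydrolysis of the hindered lactone may be incomplete. The fallback sets out from lactone 10 and returns at target 14, carrying the carboxyl carbon at the alcohol level while the acetate is installed.
   - LiAlH4 in THF reduces 10 to (2R)-1-[3,5-bis(benzyloxy)-2-(hydroxymethyl)phenyl]-13-(benzyloxy)tridecan-2-ol F5.
   - TBSCl and imidazole silylate the primary benzylic hydroxyl to give (2R)-1-[3,5-bis(benzyloxy)-2-({[tert-butyl(dimethyl)silyl]oxy}methyl)phenyl]-13-(benzyloxy)tridecan-2-ol F6.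
   - Ac2O, pyridine and DMAP give (2R)-1-[3,5-bis(benzyloxy)-2-({[tert-butyl(dimethyl)silyl]oxy}methyl)phenyl]-13-(benzyloxy)tridecan-2-yl acetate F7.
   - TBAF buffered with AcOH in THF frees (2R)-1-[3,5-bis(benzyloxy)-2-(hydroxymethyl)phenyl]-13-(benzyloxy)tridecan-2-yl acetate F8.
   - MnO2 in CH2Cl2 gives (2R)-1-[3,5-bis(benzyloxy)-2-formylphenyl]-13-(benzyloxy)tridecan-2-yl acetate F9.
   - Pinnick oxidation (NaClO2, NaH2PO4, 2-methylbut-2-ene, tBuOH/H2O) gives 2-[(2R)-2-(acetyloxy)-13-(benzyloxy)tridecyl]-4,6-bis(benzyloxy)benzoic acid F10.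
   - Hydrogenolysis over 10% Pd/C in EtOAc gives 14.

3. Step 3. Wurtz homocoupling may occur during magnesium insertion, bromide from the magnesium halide may open the epoxide, and partial direct displacement of chloride would erode the enantiomeric purity. The fallback sets out from bromide 4 and returns at epoxide 8. Coupling of 4 with allylmagnesium bromide under Li2CuCl4 catalysis in THF gives {[(tridec-12-en-1-yl)oxy]methyl}benzene F11. mCPBA in CH2Cl2 gives racemic 2-[11-(benzyloxy)undecyl]oxirane F12. Hydrolytic kinetic resolution with 0.55 equiv of water and the (R,R)-(salen)Co(OAc) complex of trivalent cobalt (salen = N,N'-bis(3,5-di-tert-butylsalicylidene)-1,2-cyclohexanediamine) should hydrolyse the (S)-enantiomer to the diol and leave (R)-epoxide 8.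

**Further compounds**

F1 | step 5 | 1,3-bis(benzyloxy)-5-bromobenzene | Brc1cc(OCc2ccccc2)cc(OCc2ccccc2)c1
F2 | step 5 | [3,5-bis(benzyloxy)phenyl]magnesium bromide | Br[Mg]c1cc(OCc2ccccc2)cc(OCc2ccccc2)c1
F3 | step 5 | (2R)-1-[3,5-bis(benzyloxy)phenyl]-13-(benzyloxy)tridecan-2-ol | O[C@H](CCCCCCCCCCCOCc1ccccc1)Cc1cc(OCc2ccccc2)cc(OCc2ccccc2)c1
F4 | step 5 | (2R)-1-[3,5-bis(benzyloxy)-2-iodophenyl]-13-(benzyloxy)tridecan-2-ol | O[C@H](CCCCCCCCCCCOCc1ccccc1)Cc1cc(OCc2ccccc2)cc(OCc2ccccc2)c1I
F5 | step 6 | (2R)-1-[3,5-bis(benzyloxy)-2-(hydroxymethyl)phenyl]-13-(benzyloxy)tridecan-2-ol | O[C@H](CCCCCCCCCCCOCc1ccccc1)Cc1cc(OCc2ccccc2)cc(OCc2ccccc2)c1CO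
F6 | step 6 | (2R)-1-[3,5-bis(benzyloxy)-2-({[tert-butyl(dimethyl)silyl]oxy}methyl)phenyl]-13-(benzyloxy)tridecan-2-ol | O[C@H](CCCCCCCCCCCOCc1ccccc1)Cc1cc(OCc2ccccc2)cc(OCc2ccccc2)c1CO[Si](C)(C)C(C)(C)C
F7 | step 6 | (2R)-1-[3,5-bis(benzyloxy)-2-({[tert-butyl(dimethyl)silyl]oxy}methyl)phenyl]-13-(benzyloxy)tridecan-2-yl acetate | CC(=O)O[C@H](CCCCCCCCCCCOCc1ccccc1)Cc1cc(OCc2ccccc2)cc(OCc2ccccc2)c1CO[Si](C)(C)C(C)(C)C
F8 | step 6 | (2R)-1-[3,5-bis(benzyloxy)-2-(hydroxymethyl)phenyl]-13-(benzyloxy)tridecan-2-yl acetate | CC(=O)O[C@H](CCCCCCCCCCCOCc1ccccc1)Cc1cc(OCc2ccccc2)cc(OCc2ccccc2)c1CO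
F9 | step 6 | (2R)-1-[3,5-bis(benzyloxy)-2-formylphenyl]-13-(benzyloxy)tridecan-2-yl acetate | CC(=O)O[C@H](CCCCCCCCCCCOCc1ccccc1)Cc1cc(OCc2ccccc2)cc(OCc2ccccc2)c1C=O
F10 | step 6 | 2-[(2R)-2-(acetyloxy)-13-(benzyloxy)tridecyl]-4,6-bis(benzyloxy)benzoic acid | CC(=O)O[C@H](CCCCCCCCCCCOCc1ccccc1)Cc1cc(OCc2ccccc2)cc(OCc2ccccc2)c1C(=O)O
F11 | step 3 | {[(tridec-12-en-1-yl)oxy]methyl}benzene | C=CCCCCCCCCCCCOCc1ccccc1
F12 | step 3 | racemic 2-[11-(benzyloxy)undecyl]oxirane | C1OC1CCCCCCCCCCCOCc1ccccc1
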